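## Retrosynthetic overview

1. The cinnamate is unveiled last by α,β-dehydrogenation of a 3-phenylpropanoate. Its C15–O acyl bond is made first, by enantioselective desymmetrising O-acylation of 3-methylpentane-1,5-diol, which sets C13.
2. The Δ1(10) alkene and H-5 come from a stereospecific reductive 1,3-transposition of a 1α-allylic alcohol (set by CBS reduction) of a halim-5(10)-en-1-one.
3. Ring A (formed second) comes from a catalyst-controlled Diels–Alder reaction of methacrolein (sets C4) with a 2-silyloxydiene carried by ring B, then Saegusa oxidation.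
4. Ring B (first ring) is bought as 2-methylcyclohex-2-enone. C8 is set by copper-catalysed asymmetric conjugate methylation, C9 by enolate alkylation with the side-chain iodide (C9–C11 bond).

Assumption 1: compounds are numbered in the order in which they enter the numbered steps; bicyclic compounds carry halimane numbering (decalin C1–C10, side chain C11–C16 on C9, C17 on C8, C18 carboxyl and C19 methyl on C4, C20 on C9).
Assumption 2: vinyl 3-phenylpropanoate is taken as a catalogue reagent.
Design note: C4 has to end on the hindered face of C5 (cis to the C8 and C9 methyls), which a direct [4+2] is unlikely to deliver. C5 is therefore left uncontrolled in step 8, erased in step 9 and re-set by reagent control in steps 11 and 12.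

## Route

Step 1
Reactants: 1 3-methylpentane-1,5-diol; 2 vinyl 3-phenylpropanoate
Product: 3 (R)-5-hydroxy-3-methylpentyl 3-phenylpropanoate
Conditions: 2 (1.1 equiv), ProPhenol [2,6-bis{[2-(hydroxydiphenylmethyl)pyrrolidin-1-yl]methyl}-4-methylphenol] (10 mol%, enantiomer giving the R monoester), ZnEt2 (20 mol%), PhMe, −20 °C
Reagents that add atoms: none
Why: Proposed new method: a Trost-type dinuclear zinc desymmetrising transacylation, known for 2-substituted propane-1,3-diols with vinyl benzoate (closest known reaction), is extended to a 3-substituted pentane-1,5-diol; the diol should bind as a bis-alkoxide bridging the two zinc centres in a chair-like metallacycle with the C3 methyl pseudo-equatorial, so that only the pro-R alkoxide sits next to the zinc-bound vinyl ester, and acyl transfer there forms the C15–O ester bond and sets C13 (R), while the minor enantiomer is drained by faster second acylation to the achiral diester (the ligand antipode is fixed by the sense found in the first run).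

Step 2
Reactants: 3 (R)-5-hydroxy-3-methylpentyl 3-phenylpropanoate
Product: 4 (S)-5-iodo-3-methylpentyl 3-phenylpropanoate
Conditions: PPh3, imidazole, I2, CH2Cl2, 0 → 23 °C
Reagents that add atoms: iodine, II
Why: Appel iodination of the primary alcohol leaves the ester and the remote stereocentre untouched (the descriptor changes to S only because iodine outranks oxygen).

Step 3
Reactants: 5 2-methylcyclohex-2-en-1-one
Product: 7 [(3R)-2,3-dimethylcyclohex-1-en-1-yl]oxy-trimethylsilane, via dimethylaluminium enolate 6 (not isolated)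
Conditions: AlMe3 (1.4 equiv), Cu(O2C-C4H3S) [copper thiophene-2-carboxylate] (2 mol%), (R)-binaphthyl-2,2'-diyl N,N-bis[(S)-1-phenylethyl]phosphoramidite (4 mol%), Et2O, −30 °C; then TMSOTf, THF, 0 °C
Reagents that add atoms: trimethylaluminium, C[Al](C)C; trimethylsilyl triflate, C[Si](C)(C)OS(=O)(=O)C(F)(F)F
Why: Copper-catalysed asymmetric conjugate addition sets C8 (3R) by ligand control, and O-silylation of the regiodefined aluminium enolate stores the C9 enolate.

Step 4
Reactants: 7 [(3R)-2,3-dimethylcyclohex-1-en-1-yl]oxy-trimethylsilane; 4 (S)-5-iodo-3-methylpentyl 3-phenylpropanoate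
Product: 9 (R)-5-[(1S,2R)-1,2-dimethyl-6-oxocyclohexyl]-3-methylpentyl 3-phenylpropanoate, via lithium enolate 8 (not isolated)
Conditions: MeLi (0.98 equiv), THF, 0 → 23 °C; then 4, HMPA, −78 → −20 °C
Reagents that add atoms: none
Why: Regiospecific enolate alkylation (conjugate addition–alkylation sequence): the primary iodide enters C9 anti to the C8 methyl, which is pseudoaxial in the enolate because of A(1,2) strain, so the quaternary centre forms with the two methyls cis (9S).

Step 5
Reactants: 9 (R)-5-[(1S,2R)-1,2-dimethyl-6-oxocyclohexyl]-3-methylpentyl 3-phenylpropanoate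
Product: 10 (5R,6S)-5,6-dimethyl-6-[(R)-3-methyl-5-(3-phenylpropanoyloxy)pentyl]cyclohex-1-en-1-yl trifluoromethanesulfonate
Conditions: LiN(SiMe3)2 (1.1 equiv), THF, −78 °C; N-(5-chloropyridin-2-yl)bis(triflyl)imide, −78 → 0 °C
Reagents that add atoms: N-(5-chloropyridin-2-yl)-1,1,1-trifluoro-N-(trifluoromethylsulfonyl)methanesulfonamide, O=S(=O)(N(c1ccc(Cl)cn1)S(=O)(=O)C(F)(F)F)C(F)(F)F
Why: Enol triflate formation: the ketone can enolise only towards C5 (C9 is quaternary) and is far more acidic than the ester, so a single vinyl triflate results.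

Step 6
Reactants: 10 (5R,6S)-5,6-dimethyl-6-[(R)-3-methyl-5-(3-phenylpropanoyloxy)pentyl]cyclohex-1-en-1-yl trifluoromethanesulfonate
Product: 12 (R)-5-[(1S,6R)-2-acetyl-1,6-dimethylcyclohex-2-en-1-yl]-3-methylpentyl 3-phenylpropanoate, via ethoxydiene 11 (not isolated)
Conditions: Bu3Sn-C(OEt)=CH2, Pd(PPh3)4 (5 mol%), LiCl, THF, 65 °C; then 1 M HCl, 23 °C
Reagents that add atoms: tributyl(1-ethoxyvinyl)stannane, CCCC[Sn](CCCC)(CCCC)C(=C)OCC; water, O
Why: Stille coupling with an acyl-anion equivalent followed by enol ether hydrolysis installs C1 and C2 as an acetyl group on C10.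

Step 7
Reactants: 12 (R)-5-[(1S,6R)-2-acetyl-1,6-dimethylcyclohex-2-en-1-yl]-3-methylpentyl 3-phenylpropanoate
Product: 13 (R)-5-[(1S,6R)-2-[1-(tert-butyldimethylsilyloxy)vinyl]-1,6-dimethylcyclohex-2-en-1-yl]-3-methylpentyl 3-phenylpropanoate
Conditions: TBSOTf, Et3N, CH2Cl2, 0 °C
Reagents that add atoms: tert-butyldimethylsilyl triflate, CC(C)(C)[Si](C)(C)OS(=O)(=O)C(F)(F)F
Why: Soft enolisation of the methyl ketone (its only α-hydrogens) gives the 2-silyloxydiene; the ester is silylated far more slowly.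

Step 8
Reactants: 13 (R)-5-[(1S,6R)-2-[1-(tert-butyldimethylsilyloxy)vinyl]-1,6-dimethylcyclohex-2-en-1-yl]-3-methylpentyl 3-phenylpropanoate; 14 methacrolein
Product: 15 (4S,8R,9S,13R)-1-(tert-butyldimethylsilyloxy)-18-oxohalim-1(10)-en-15-yl 3-phenylpropanoate as a mixture of C5 epimers
Conditions: 14 (3 equiv), (S)-3,3-diphenyl-1-(2-methylphenyl)tetrahydro-1H,3H-pyrrolo[1,2-c][1,3,2]oxazaborole·HNTf2 (20 mol%), CH2Cl2, −78 → −40 °C; Et3N quench
Reagents that add atoms: none
Why: Corey-type oxazaborolidinium-catalysed Diels–Alder reaction closes ring A: the silyloxy group directs the enal CH2 to C2 and the α-carbon to C5, and the catalyst exposes one face of the s-trans enal so that C4 is S whichever diene face or endo/exo mode reacts, while C5 forms as a mixture that the next step removes.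

Step 9
Reactants: 15 (4S,8R,9S,13R)-1-(tert-butyldimethylsilyloxy)-18-oxohalim-1(10)-en-15-yl 3-phenylpropanoate
Product: 16 (4S,8R,9S,13R)-1,18-dioxohalim-5(10)-en-15-yl 3-phenylpropanoate
Conditions: Pd(OAc)2 (1.1 equiv), MeCN, 23 → 40 °C
Reagents that add atoms: none
Why: Saegusa–Ito oxidation: the palladium enolate at C10 can lose only H-5 (C9 carries no hydrogen), so both C5 epimers converge on one enone and the C5 stereocentre is erased.

Step 10
Reactants: 16 (4S,8R,9S,13R)-1,18-dioxohalim-5(10)-en-15-yl 3-phenylpropanoate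
Product: 18 methyl (4S,8R,9S,13R)-1-oxo-15-(3-phenylpropanoyloxy)halim-5(10)-en-18-oate, via carboxylic acid 17 (not isolated)
Conditions: NaClO2, NaH2PO4, 2-methylbut-2-ene, t-BuOH/H2O, 0 °C; crude acid, then TMSCHN2, MeOH/PhMe, 0 °C
Reagents that add atoms: sodium chlorite, [Na+].[O-]Cl=O; (trimethylsilyl)diazomethane, C[Si](C)(C)C=[N+]=[N-]
Why: Pinnick oxidation of the non-enolisable neopentyl aldehyde and methylation of the hindered acid give the C18 methyl ester without touching C4.

Step 11
Reactants: 18 methyl (4S,8R,9S,13R)-1-oxo-15-(3-phenylpropanoyloxy)halim-5(10)-en-18-oate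
Product: 19 methyl (1S,4S,8R,9S,13R)-1-hydroxy-15-(3-phenylpropanoyloxy)halim-5(10)-en-18-oate
Conditions: (R)-1-methyl-3,3-diphenyltetrahydro-1H,3H-pyrrolo[1,2-c][1,3,2]oxazaborole [(R)-methyl-CBS catalyst] (0.5 equiv), BH3·SMe2, THF, −30 → 0 °C
Reagents that add atoms: none
Why: Corey–Bakshi–Shibata 1,2-reduction: the catalyst treats the tetrasubstituted alkenyl side as the large group and delivers hydride to give the 1S (1α) allylic alcohol by reagent control; the esters are inert.

Step 12
Reactants: 19 methyl (1S,4S,8R,9S,13R)-1-hydroxy-15-(3-phenylpropanoyloxy)halim-5(10)-en-18-oate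
Product: 22 methyl (4S,5S,8R,9S,13R)-15-(3-phenylpropanoyloxy)halim-1(10)-en-18-oate, via sulfonylhydrazine 20 (not isolated), via allylic diazene 21 (not isolated)
Conditions: 2-O2NC6H4SO2NHNH2, PPh3, EtO2CN=NCO2Et, N-methylmorpholine, −30 → 23 °C
Reagents that add atoms: none
Why: Myers reductive 1,3-transposition: Mitsunobu inversion puts nitrogen on the β-face of C1, loss of sulfinic acid gives the allylic diazene, and its retro-ene loss of N2 delivers hydrogen suprafacially to the β-face of C5 (5S, cis to the C9 side chain and to the ester) while the alkene moves to C1=C10.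

Step 13
Reactants: 22 methyl (4S,5S,8R,9S,13R)-15-(3-phenylpropanoyloxy)halim-1(10)-en-18-oate
Product: 23 methyl (4S,5S,8R,9S,13R)-15-[(E)-3-phenylprop-2-enoyloxy]halim-1(10)-en-18-oate
Conditions: lithium 2,2,6,6-tetramethylpiperidide (1.2 equiv), THF, −40 °C; ZnCl2; [Pd(allyl)Cl]2 (2.5 mol%), allyl pivalate, 60 °C
Reagents that add atoms: none
Why: Allyl-palladium-catalysed α,β-dehydrogenation of an ester through its zinc enolate (Newhouse): only the 3-phenylpropanoate has α-hydrogens (the C18 ester is quaternary at C4), and β-hydride elimination gives the conjugated (E)-cinnamate.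

## Compound list

1 | 3-methylpentane-1,5-diol | CC(CCO)CCO | starting material
2 | vinyl 3-phenylpropanoate | C=COC(=O)CCc1ccccc1 | starting material
3 | (R)-5-hydroxy-3-methylpentyl 3-phenylpropanoate | OCC[C@@H](C)CCOC(=O)CCc1ccccc1 | intermediate
4 | (S)-5-iodo-3-methylpentyl 3-phenylpropanoate | ICC[C@@H](C)CCOC(=O)CCc1ccccc1 | intermediate
5 | 2-methylcyclohex-2-en-1-one | CC1=CCCCC1=O | starting material
6 | dimethylaluminium (3R)-2,3-dimethylcyclohex-1-en-1-olate | C[Al](C)OC1=C(C)[C@H](C)CCC1 | intermediate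
7 | [(3R)-2,3-dimethylcyclohex-1-en-1-yl]oxy-trimethylsilane | C[Si](C)(C)OC1=C(C)[C@H](C)CCC1 | intermediate
8 | lithium (3R)-2,3-dimethylcyclohex-1-en-1-olate | [Li]OC1=C(C)[C@H](C)CCC1 | intermediate
9 | (R)-5-[(1S,2R)-1,2-dimethyl-6-oxocyclohexyl]-3-methylpentyl 3-phenylpropanoate | O=C1CCC[C@@H](C)[C@]1(C)CC[C@@H](C)CCOC(=O)CCc1ccccc1 | intermediate
10 | (5R,6S)-5,6-dimethyl-6-[(R)-3-methyl-5-(3-phenylpropanoyloxy)pentyl]cyclohex-1-en-1-yl trifluoromethanesulfonate | O=S(=O)(OC1=CCC[C@@H](C)[C@]1(C)CC[C@@H](C)CCOC(=O)CCc1ccccc1)C(F)(F)F | intermediate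
11 | (R)-5-[(1S,6R)-2-(1-ethoxyvinyl)-1,6-dimethylcyclohex-2-en-1-yl]-3-methylpentyl 3-phenylpropanoate | C=C(OCC)C1=CCC[C@@H](C)[C@]1(C)CC[C@@H](C)CCOC(=O)CCc1ccccc1 | intermediate
12 | (R)-5-[(1S,6R)-2-acetyl-1,6-dimethylcyclohex-2-en-1-yl]-3-methylpentyl 3-phenylpropanoate | CC(=O)C1=CCC[C@@H](C)[C@]1(C)CC[C@@H](C)CCOC(=O)CCc1ccccc1 | intermediate
13 | (R)-5-[(1S,6R)-2-[1-(tert-butyldimethylsilyloxy)vinyl]-1,6-dimethylcyclohex-2-en-1-yl]-3-methylpentyl 3-phenylpropanoate | C=C(O[Si](C)(C)C(C)(C)C)C1=CCC[C@@H](C)[C@]1(C)CC[C@@H](C)CCOC(=O)CCc1ccccc1 | intermediate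
14 | methacrolein (2-methylprop-2-enal) | CC(=C)C=O | starting material
15 | (4S,8R,9S,13R)-1-(tert-butyldimethylsilyloxy)-18-oxohalim-1(10)-en-15-yl 3-phenylpropanoate, C5 epimers | O=C[C@@]1(C)CCC(O[Si](C)(C)C(C)(C)C)=C2C1CC[C@@H](C)[C@]2(C)CC[C@@H](C)CCOC(=O)CCc1ccccc1 | intermediate
16 | (4S,8R,9S,13R)-1,18-dioxohalim-5(10)-en-15-yl 3-phenylpropanoate | O=C[C@@]1(C)CCC(=O)C2=C1CC[C@@H](C)[C@]2(C)CC[C@@H](C)CCOC(=O)CCc1ccccc1 | intermediate
17 | (4S,8R,9S,13R)-1-oxo-15-(3-phenylpropanoyloxy)halim-5(10)-en-18-oic acid | OC(=O)[C@@]1(C)CCC(=O)C2=C1CC[C@@H](C)[C@]2(C)CC[C@@H](C)CCOC(=O)CCc1ccccc1 | intermediate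
18 | methyl (4S,8R,9S,13R)-1-oxo-15-(3-phenylpropanoyloxy)halim-5(10)-en-18-oate | COC(=O)[C@@]1(C)CCC(=O)C2=C1CC[C@@H](C)[C@]2(C)CC[C@@H](C)CCOC(=O)CCc1ccccc1 | intermediate
19 | methyl (1S,4S,8R,9S,13R)-1-hydroxy-15-(3-phenylpropanoyloxy)halim-5(10)-en-18-oate | COC(=O)[C@@]1(C)CC[C@H](O)C2=C1CC[C@@H](C)[C@]2(C)CC[C@@H](C)CCOC(=O)CCc1ccccc1 | intermediate
20 | methyl (1R,4S,8R,9S,13R)-1-[1-(2-nitrophenylsulfonyl)hydrazinyl]-15-(3-phenylpropanoyloxy)halim-5(10)-en-18-oate | COC(=O)[C@@]1(C)CC[C@@H](N(N)S(=O)(=O)c3ccccc3[N+](=O)[O-])C2=C1CC[C@@H](C)[C@]2(C)CC[C@@H](C)CCOC(=O)CCc1ccccc1 | intermediate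
21 | methyl (1R,4S,8R,9S,13R)-1-diazenyl-15-(3-phenylpropanoyloxy)halim-5(10)-en-18-oate | COC(=O)[C@@]1(C)CC[C@@H](N=N)C2=C1CC[C@@H](C)[C@]2(C)CC[C@@H](C)CCOC(=O)CCc1ccccc1 | intermediate
22 | methyl (4S,5S,8R,9S,13R)-15-(3-phenylpropanoyloxy)halim-1(10)-en-18-oate | COC(=O)[C@@]1(C)CCC=C2[C@@H]1CC[C@@H](C)[C@]2(C)CC[C@@H](C)CCOC(=O)CCc1ccccc1 | intermediate
23 | methyl (4S,5S,8R,9S,13R)-15-[(E)-3-phenylprop-2-enoyloxy]halim-1(10)-en-18-oate | COC(=O)[C@@]1(C)CCC=C2[C@@H]1CC[C@@H](C)[C@]2(C)CC[C@@H](C)CCOC(=O)/C=C/c1ccccc1 | target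

## Step count and risks

Total step count: 13. Longest linear sequence: 12 steps (1 → 3 → 4 → 9 → … → 23, steps 1, 2 and 4–13); step 3 is the only side branch.

The three steps most likely to fail:

Step 1 (the proposed new method). The enantiotopic hydroxyls are far from the C3 stereocentre, so the enantiomeric excess may be low, and double acylation costs material. Fallback with known chemistry, setting out from 2 and coming back at 3: purchased (R)-citronellol F1 is acylated with 2 by immobilised Candida antarctica lipase B in hexane to give (R)-citronellyl 3-phenylpropanoate F2. Ozonolysis with Me2S work-up gives (R)-3-methyl-6-oxohexyl 3-phenylpropanoate F3. TMSCl, Et3N and NaI in MeCN give the silyl enol ether (R)-3-methyl-6-(trimethylsilyloxy)hex-5-en-1-yl 3-phenylpropanoate F4. A second ozonolysis with NaBH4 work-up removes one carbon and gives 3, with C13 taken from the chiral pool.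

Step 8. The new C4–C5 bond joins a quaternary carbon to a ring carbon next to the quaternary C9, so the reaction may stop at the Mukaiyama–Michael stage or lose catalyst control at C4. Fallback setting out from 12 and coming back at 18: the kinetic lithium dienolate of 12 (LDA, THF, −78 °C) undergoes an anionic double Michael annulation with methyl methacrylate, and the resulting C10 enolate is trapped with TMSCl to give methyl (8R,9S,13R)-15-(3-phenylpropanoyloxy)-1-(trimethylsilyloxy)halim-1(10)-en-18-oate F5 (mixed at C4 and C5). Pd(OAc)2 in MeCN then gives 18 directly. C4 then rests on substrate control, so the C4 epimer must be separated at 18.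

Step 12. The Mitsunobu displacement at C1 is hindered by the tetrasubstituted alkene and the neighbouring quaternary C9, so elimination may compete. Fallback setting out from 19 and coming back at 22: formic acid, dicyclohexylcarbodiimide and 4-dimethylaminopyridine give methyl (1S,4S,8R,9S,13R)-1-formyloxy-15-(3-phenylpropanoyloxy)halim-5(10)-en-18-oate F6. Pd(OAc)2 with PBu3 in dioxane at reflux (Tsuji hydrogenolysis of an allylic formate) then ionises the formate with inversion and delivers hydride from palladium to the ring-fusion carbon C5 on the β-face, giving 22 with loss of CO2.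

## Further compounds

F1 | step 1 | (R)-citronellol | CC(C)=CCC[C@@H](C)CCO
F2 | step 1 | (R)-citronellyl 3-phenylpropanoate | CC(C)=CCC[C@@H](C)CCOC(=O)CCc1ccccc1
F3 | step 1 | (R)-3-methyl-6-oxohexyl 3-phenylpropanoate | O=CCC[C@@H](C)CCOC(=O)CCc1ccccc1
F4 | step 1 | (R)-3-methyl-6-(trimethylsilyloxy)hex-5-en-1-yl 3-phenylpropanoate | C[Si](C)(C)OC=CC[C@@H](C)CCOC(=O)CCc1ccccc1
F5 | step 8 | methyl (8R,9S,13R)-15-(3-phenylpropanoyloxy)-1-(trimethylsilyloxy)halim-1(10)-en-18-oate, mixed at C4 and C5 | COC(=O)C1(C)CCC(O[Si](C)(C)C)=C2C1CC[C@@H](C)[C@]2(C)CC[C@@H](C)CCOC(=O)CCc1ccccc1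
F6 | step 12 | methyl (1S,4S,8R,9S,13R)-1-formyloxy-15-(3-phenylpropanoyloxy)halim-5(10)-en-18-oate | COC(=O)[C@@]1(C)CC[C@H](OC=O)C2=C1CC[C@@H](C)[C@]2(C)CC[C@@H](C)CCOC(=O)CCc1ccccc1
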